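The data were generated by integration with made-up constants.

**Note for whoever takes over the bench**

| flask | free monomer | initiator | temperature | remark | time |
|---|---|---|---|---|---|
| grey | 0.013 M | 1.4 mol% | 5 °C | run made earlier |  |
| blue | 0.013 M | 2.2 mol% | 16 °C | run made earlier |  |
| ochre | 0.0065 M | 1 mol% | 5 °C | run made earlier |  |
| theta | 0.013 M | 1 mol% | 0 °C |  | 15 min |
| beta | 0.013 M | 1 mol% | 10 °C |  | 15 min |
| gamma | 0.013 M | 1 mol% | 20 °C |  | 15 min |

| run | time / min | free monomer / % | monomer in chains / % |
|---|---|---|---|
| grey | 1.33 | 83.2 | 17.9 |
| grey | 2.50 | 69.1 | 32.9 |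
| grey | 4.00 | 49.8 | 50.8 |
| grey | 8.00 | 21.2 | 80.2 |
| grey | 15.0 | 5.1 | 92.6 |
| blue | 1.33 | 48.1 | 50.7 |
| blue | 2.50 | 22.1 | 77.6 |
| blue | 5.00 | 4.7 | 92.5 |
| blue | 6.00 | 4.4 | 92.2 |
| ochre | 3.00 | 85.5 | 14.4 |
| ochre | 6.00 | 68.7 | 29.3 |
| ochre | 10.0 | 51.8 | 48.3 |
| ochre | 12.0 | 43.6 | 55.4 |
| ochre | 15.0 | 35.2 | 64.4 |

(each reading ± 1 percentage point)

- the analysis behind the earlier runs scatters by 1 percentage point, standard deviation
- steps under discussion: free monomer + living end -> monomer in chains + living end; free monomer + initiator -> living end + monomer in chains; monomer in chains -> over-reaction product; 2 initiator -> spent initiator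

- which of these there is most of at the end, counted by the free monomer in it, theta (monomer in chains / free monomer)
- which of these there is most of at the end, counted by the free monomer in it, beta (monomer in chains / free monomer)
- which of these there is most of at the end, counted by the free monomer in it, gamma (monomer in chains / free monomer)
- amount of the one of these that there is most of at the end, in percent of the free monomer charged, theta
- amount of the one of these that there is most of at the end, in percent of the free monomer charged, beta
- amount of the one of these that there is most of at the end, in percent of the free monomer charged, gamma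

1. At early times the free monomer and monomer in chains of the grey run summed to 101% of the charge. At 15.0 min they summed to 97.7%. The blue run was short by 3.4 percentage points at 6.00 min. I booked these gaps as over-reaction product.

2. So I expected chains to be an intermediate, with over-reaction product at the far end. The question was the pace. For each run I divided the gap by the last chain reading and by the time since half the chains stood. That gave 0.00226 min⁻¹ for grey at 5 °C and 0.00790 min⁻¹ for blue at 16 °C. These rest on gaps of a few points, against a scatter of 1 point.

3. I carried the same ratio per degree on to gamma at 20 °C, which gave 0.0124 min⁻¹. This is k_L, the chain-loss constant: the fraction of chains lost per minute in gamma. It is a first-order constant, so the chain half-life in gamma came to 55.9 min.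

4. Do not leave gamma standing. By my reckoning, chains born at the start of gamma keep 83.0% by 15 min.

5. The forecast gave monomer in chains as the main species, at 77%, 91% and 88% for theta, beta and gamma: “Monomer in chains dominates throughout”. My gamma figure was the survival of the earliest chains, not an amount in the flask, and it stood lower than the forecast's gamma amount.

**Result.** Gamma gave 77.2% monomer in chains, 11 points under the forecast; theta gave 75.7% and beta 91.0%. In gamma, half of the making of chains up to 15 min was done by 1.80 min. Counting all gamma chains as born at that time, my k_L of 0.0124 min⁻¹ gave 84.9% at 15 min, which was 7.7 points more than the flask held.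

    free monomer + living end → monomer in chains + living end, rate k1*[living end]*[free monomer] (k = 14.0 L mol⁻¹ s⁻¹, Ea = 49.0 kJ mol⁻¹)
    free monomer + initiator → living end + monomer in chains (k = 1.60 L mol⁻¹ s⁻¹, Ea = 44.0 kJ mol⁻¹)
    monomer in chains → over-reaction product (k = 1.70 × 10⁻⁵ s⁻¹, Ea = 100 kJ mol⁻¹)
    2 initiator → spent initiator (k = 13.0 L mol⁻¹ s⁻¹, Ea = 46.0 kJ mol⁻¹)
    (constants at 0 °C)

Gamma left until 40 min: from 77.2%, k_L gave 56.6%. The computed value was 46.3%.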